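**Retrosynthetic overview**
1. The target comes from its 8,9‑diol 15‑silyl ether by O8 angeloylation, O9 acetylation and desilylation.
2. Key disconnection C7–C8, which also closes the ten‑membered ring: a dioxolan‑4‑yl radical at C8 (C–H abstraction on the 8,9‑acetonide) adds to C7 of a 3‑(phenylsulfonylmethyl)butenolide and expels PhSO2•. One step gives the ring, C7, C8 and the exo‑methylene lactone.
3. The seco precursor comes from cross‑metathesis (C1=C10) of a butenolide diene with an acrylate made from D‑glyceraldehyde acetonide (alkyne, then Markovnikov hydromethoxycarbonylation; C9 from the chiral pool).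
4. The butenolide fragment comes from acrolein and a propargyl ether: acetylide addition, Sharpless kinetic resolution (C6), hydroxyl‑directed hydroalumination/iodination (C4=C5 geometry), acylation, ring‑closing metathesis, Negishi coupling (C3–C4).
5. Ring order: butenolide first (ring‑closing metathesis), ten‑membered carbocycle second (radical step), in which the butenolide becomes the α‑methylene‑γ‑lactone.

Atom labels (germacrane numbering): lactone O–C6, C7, C11(=C13), C12(=O); C8 (O‑angelate), C9 (OAc), C10 (bears C14 ester)=C1, C2, C3, C4 (bears C15)=C5.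
Assumption: the target is taken exactly as drawn: 6R,7S,8S,9S; both ring alkenes E by CIP (ring‑cis); the (Z)‑2‑methylbut‑2‑enoate is the angelate.

**Route**

Step 1
Reactants: 1 2‑(bromomethyl)prop‑2‑enoic acid
Product: 2 2‑[(phenylsulfonyl)methyl]prop‑2‑enoic acid
Conditions: PhSO2Na (1.2 equiv), MeOH, reflux
Reagents that add atoms: sodium benzenesulfinate, [Na+].[O-]S(=O)c1ccccc1
Why: S‑alkylation of the sulfinate by the allylic bromide (SN2 or SN2′ give the same product), the standard way to 2‑(sulfonylmethyl)acrylates.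

Step 2
Reactants: 3 tert‑butyl(diphenyl)(prop‑2‑yn‑1‑yloxy)silane; 4 acrolein
Product: 6 rac‑6‑[(tert‑butyldiphenylsilyl)oxy]hex‑1‑en‑4‑yn‑3‑ol, via lithium acetylide 5 (not isolated)
Conditions: n‑BuLi, THF, −78 °C; then acrolein, −78 °C; aq. NH4Cl
Reagents that add atoms: none
Why: 1,2‑addition of a lithium acetylide to an enal gives the racemic C6 carbinol carrying C7 (vinyl), C5≡C4 and C15.

Step 3
Reactants: 6 rac‑6‑[(tert‑butyldiphenylsilyl)oxy]hex‑1‑en‑4‑yn‑3‑ol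
Product: 7 (3S)‑6‑[(tert‑butyldiphenylsilyl)oxy]hex‑1‑en‑4‑yn‑3‑ol
Conditions: Ti(OiPr)4 (15 mol%), L‑(+)‑diisopropyl tartrate (18 mol%), t‑BuOOH (0.6 equiv), 4 Å MS, CH2Cl2, −20 °C
Reagents that add atoms: none
Why: Sharpless kinetic resolution: with the L‑(+)‑tartrate the (3R)‑alcohol is epoxidised at its vinyl group and the (3S)‑alcohol is recovered (at most 50%), which fixes C6.

Step 4
Reactants: 7 (3S)‑6‑[(tert‑butyldiphenylsilyl)oxy]hex‑1‑en‑4‑yn‑3‑ol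
Product: 9 (3S,4Z)‑6‑[(tert‑butyldiphenylsilyl)oxy]‑5‑iodohexa‑1,4‑dien‑3‑ol, via cyclic alkenylalanate 8 (not isolated)
Conditions: NaAlH2(OCH2CH2OMe)2, THF, 0 °C; then I2, −78 °C
Reagents that add atoms: iodine, II
Why: Hydroxyl‑directed trans‑hydroalumination of the propargylic alcohol puts H on C5 and Al on C4 (five‑membered alanate), and iodinolysis with retention gives the Z‑iodide with I cis to C6, which fixes the later ring‑cis C4=C5 geometry.

Step 5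
Reactants: 2 2‑[(phenylsulfonyl)methyl]prop‑2‑enoic acid; 9 (3S,4Z)‑6‑[(tert‑butyldiphenylsilyl)oxy]‑5‑iodohexa‑1,4‑dien‑3‑ol
Product: 11 (3S,4Z)‑6‑[(tert‑butyldiphenylsilyl)oxy]‑5‑iodohexa‑1,4‑dien‑3‑yl 2‑[(phenylsulfonyl)methyl]prop‑2‑enoate, via acid chloride 10 (not isolated)
Conditions: 2, (COCl)2, cat. DMF, CH2Cl2, 0 °C to rt; then 9, 2,6‑lutidine, CH2Cl2, −20 to 0 °C
Reagents that add atoms: none
Why: Acyl chloride esterification with a hindered, non‑nucleophilic base, which does not attack the allyl sulfone and leaves C6 untouched.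

Step 6
Reactants: 11 (3S,4Z)‑6‑[(tert‑butyldiphenylsilyl)oxy]‑5‑iodohexa‑1,4‑dien‑3‑yl 2‑[(phenylsulfonyl)methyl]prop‑2‑enoate
Product: 12 (5S)‑5‑[(1Z)‑3‑[(tert‑butyldiphenylsilyl)oxy]‑2‑iodoprop‑1‑en‑1‑yl]‑3‑[(phenylsulfonyl)methyl]furan‑2(5H)‑one
Conditions: second‑generation Hoveyda–Grubbs catalyst (5 mol%), toluene (5 mM), 80 °C
Reagents that add atoms: none
Why: Ring‑closing metathesis between the carbinol vinyl group and the 1,1‑disubstituted acrylate gives the α‑substituted butenolide (C7=C11), while the trisubstituted iodoalkene is inert.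

Step 7
Reactants: 12 (5S)‑5‑[(1Z)‑3‑[(tert‑butyldiphenylsilyl)oxy]‑2‑iodoprop‑1‑en‑1‑yl]‑3‑[(phenylsulfonyl)methyl]furan‑2(5H)‑one; 13 but‑3‑en‑1‑ylzinc bromide
Product: 14 (5R)‑5‑[(1E)‑2‑{[(tert‑butyldiphenylsilyl)oxy]methyl}hexa‑1,5‑dien‑1‑yl]‑3‑[(phenylsulfonyl)methyl]furan‑2(5H)‑one
Conditions: 13 (1.5 equiv, THF), Pd(dppf)Cl2 (5 mol%), THF, 25 °C
Reagents that add atoms: none
Why: Negishi sp2–sp3 coupling with retention of alkene geometry puts C3 cis to C6 (the CIP labels change to 5R and E, the spatial arrangement does not).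

Step 8
Reactants: 15 (R)‑2,2‑dimethyl‑1,3‑dioxolane‑4‑carbaldehyde
Product: 16 (4S)‑4‑ethynyl‑2,2‑dimethyl‑1,3‑dioxolane
Conditions: dimethyl (1‑diazo‑2‑oxopropyl)phosphonate, K2CO3, MeOH, 0 °C to rt
Reagents that add atoms: dimethyl (1‑diazo‑2‑oxopropyl)phosphonate, CC(=O)C(=[N+]=[N-])P(=O)(OC)OC
Why: Ohira–Bestmann homologation of the aldehyde to the terminal alkyne under mild base keeps the stereocentre (future C9).

Step 9
Reactants: 16 (4S)‑4‑ethynyl‑2,2‑dimethyl‑1,3‑dioxolane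
Product: 17 methyl 2‑[(4S)‑2,2‑dimethyl‑1,3‑dioxolan‑4‑yl]prop‑2‑enoate
Conditions: Pd(OAc)2 (1 mol%), 2‑(diphenylphosphino)pyridine (30 mol%), CH3SO3H (30 mol%), CO (20 bar), MeOH (5 equiv), N‑methylpyrrolidone, 45 °C
Reagents that add atoms: carbon monoxide, [C-]#[O+]; methanol, CO
Why: Palladium‑catalysed Markovnikov hydromethoxycarbonylation of a terminal alkyne (Drent‑type) gives the 2‑substituted acrylate (C10 with the C14 ester) without touching C9.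

Step 10
Reactants: 14 (5R)‑5‑[(1E)‑2‑{[(tert‑butyldiphenylsilyl)oxy]methyl}hexa‑1,5‑dien‑1‑yl]‑3‑[(phenylsulfonyl)methyl]furan‑2(5H)‑one; 17 methyl 2‑[(4S)‑2,2‑dimethyl‑1,3‑dioxolan‑4‑yl]prop‑2‑enoate
Product: 18 methyl (2E,6E)‑6‑{[(tert‑butyldiphenylsilyl)oxy]methyl}‑2‑[(4S)‑2,2‑dimethyl‑1,3‑dioxolan‑4‑yl]‑7‑{(2R)‑5‑oxo‑4‑[(phenylsulfonyl)methyl]‑2,5‑dihydrofuran‑2‑yl}hepta‑2,6‑dienoate
Conditions: 17 (3 equiv), second‑generation Hoveyda–Grubbs catalyst (10 mol%), CH2Cl2, 40 °C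
Reagents that add atoms: none
Why: Cross‑metathesis of the only terminal olefin with the 1,1‑disubstituted acrylate gives the trisubstituted enoate with the alkyl chain trans to CO2Me, the usual outcome for 2‑substituted acrylates, which places C2 cis to C9.

Step 11
Reactants: 18 methyl (2E,6E)‑6‑{[(tert‑butyldiphenylsilyl)oxy]methyl}‑2‑[(4S)‑2,2‑dimethyl‑1,3‑dioxolan‑4‑yl]‑7‑{(2R)‑5‑oxo‑4‑[(phenylsulfonyl)methyl]‑2,5‑dihydrofuran‑2‑yl}hepta‑2,6‑dienoate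
Product: 19 methyl (1(10)E,4E,6R,7S,8S,9S)‑15‑[(tert‑butyldiphenylsilyl)oxy]‑8,9‑(isopropylidenedioxy)germacra‑1(10),4,11(13)‑trien‑12,6‑olid‑14‑oate
Conditions: (n‑Bu4N)4[W10O32] (5 mol%), MeCN (2 mM, degassed), 390 nm LEDs, 25 °C
Reagents that add atoms: none
Why: Proposed new method: photoexcited decatungstate abstracts a hydrogen atom from the open, hydridic O–CH2 (C8) of the acetonide, the nucleophilic dioxolan‑4‑yl radical adds 10‑exo to the butenolide β‑carbon C7 anti to the C9 substituent (trans‑acetonide, C8 S) and anti to the C6 side chain (trans‑lactone, C7 S), and the α‑lactone radical expels PhSO2• (radical allylation, SH2′) to give the exo‑methylene while the sulfonyl radical takes the hydrogen back from the reduced polyoxotungstate; the closest known reactions are decatungstate C–H alkylation and allylation of dioxolanes with electron‑poor alkenes and allyl sulfones, trans‑selective additions of tartrate‑type dioxolanyl radicals, anti additions to 5‑substituted butenolides and photoredox Giese macrocyclisations.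

Step 12
Reactants: 19 methyl (1(10)E,4E,6R,7S,8S,9S)‑15‑[(tert‑butyldiphenylsilyl)oxy]‑8,9‑(isopropylidenedioxy)germacra‑1(10),4,11(13)‑trien‑12,6‑olid‑14‑oate
Product: 20 methyl (1(10)E,4E)‑15‑[(tert‑butyldiphenylsilyl)oxy]‑8,9‑dihydroxygermacra‑1(10),4,11(13)‑trien‑12,6‑olid‑14‑oate, configured at C6–C9 as in 19 (CIP: 6R,7R,8S,9S, the C7 label changes with the free 8‑OH)
Conditions: AcOH/H2O (4:1), 45 °C
Reagents that add atoms: none
Why: Mild acid hydrolysis of the acetonide, under which the TBDPS ether, the esters and the α‑methylene lactone survive and no stereocentre is touched.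

Step 13
Reactants: 20 methyl (1(10)E,4E)‑15‑[(tert‑butyldiphenylsilyl)oxy]‑8,9‑dihydroxygermacra‑1(10),4,11(13)‑trien‑12,6‑olid‑14‑oate; 21 angelic acid, (2Z)‑2‑methylbut‑2‑enoic acid
Product: 23 methyl (1(10)E,4E,6R,7S,8S,9S)‑8‑(angeloyloxy)‑15‑[(tert‑butyldiphenylsilyl)oxy]‑9‑hydroxygermacra‑1(10),4,11(13)‑trien‑12,6‑olid‑14‑oate, via mixed anhydride 22 (not isolated)
Conditions: 21, 2,4,6‑trichlorobenzoyl chloride, Et3N, toluene, rt; then 20 (1.0 equiv), toluene, 60 °C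
Reagents that add atoms: none
Why: Yamaguchi‑type mixed‑anhydride acylation without DMAP, which transfers the angelate without Z→E isomerisation, is expected to go to O8 because the C9 hydroxyl is the deactivated carbinol next to the acrylate carbon and hydrogen‑bonded to the C14 ester.

Step 14
Reactants: 23 methyl (1(10)E,4E,6R,7S,8S,9S)‑8‑(angeloyloxy)‑15‑[(tert‑butyldiphenylsilyl)oxy]‑9‑hydroxygermacra‑1(10),4,11(13)‑trien‑12,6‑olid‑14‑oate
Product: 24 methyl (1(10)E,4E,6R,7S,8S,9S)‑9‑acetoxy‑8‑(angeloyloxy)‑15‑[(tert‑butyldiphenylsilyl)oxy]germacra‑1(10),4,11(13)‑trien‑12,6‑olid‑14‑oate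
Conditions: Ac2O, pyridine, DMAP (5 mol%), CH2Cl2, 0 °C
Reagents that add atoms: acetic anhydride, CC(=O)OC(C)=O
Why: Standard acetylation of the one remaining secondary hydroxyl (O9).

Step 15
Reactants: 24 methyl (1(10)E,4E,6R,7S,8S,9S)‑9‑acetoxy‑8‑(angeloyloxy)‑15‑[(tert‑butyldiphenylsilyl)oxy]germacra‑1(10),4,11(13)‑trien‑12,6‑olid‑14‑oate
Product: 25 CNP0216801.4, methyl (3aS,4S,5S,6E,10E,11aR)‑5‑(acetyloxy)‑10‑(hydroxymethyl)‑3‑methylidene‑4‑{[(2Z)‑2‑methylbut‑2‑enoyl]oxy}‑2‑oxo‑2,3,3a,4,5,8,9,11a‑octahydrocyclodeca[b]furan‑6‑carboxylate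
Conditions: HF·pyridine, pyridine, THF, 0 °C to rt
Reagents that add atoms: none
Why: Buffered fluoride desilylation frees the primary allylic C15 hydroxyl under non‑basic conditions that spare the acetate, the angelate and the α‑methylene lactone.

**Compound list**
1 | 2‑(bromomethyl)prop‑2‑enoic acid | C=C(CBr)C(=O)O | starting material
2 | 2‑[(phenylsulfonyl)methyl]prop‑2‑enoic acid | C=C(CS(=O)(=O)c1ccccc1)C(=O)O | intermediate
3 | tert‑butyl(diphenyl)(prop‑2‑yn‑1‑yloxy)silane (commercial TBDPS ether of propargyl alcohol) | C#CCO[Si](c1ccccc1)(c1ccccc1)C(C)(C)C | starting material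
4 | acrolein | C=CC=O | starting material
5 | lithium acetylide of 3 | [Li]C#CCO[Si](c1ccccc1)(c1ccccc1)C(C)(C)C | intermediate
6 | rac‑6‑[(tert‑butyldiphenylsilyl)oxy]hex‑1‑en‑4‑yn‑3‑ol | C=CC(O)C#CCO[Si](c1ccccc1)(c1ccccc1)C(C)(C)C | intermediate
7 | (3S)‑6‑[(tert‑butyldiphenylsilyl)oxy]hex‑1‑en‑4‑yn‑3‑ol | C=C[C@H](O)C#CCO[Si](c1ccccc1)(c1ccccc1)C(C)(C)C | intermediate
8 | cyclic alkenylalanate (sodium 2,2‑bis(2‑methoxyethoxy)‑2,5‑dihydro‑1,2‑oxaaluminol‑2‑uide from 7) | [Na+].C=C[C@H]1C=C(CO[Si](c2ccccc2)(c2ccccc2)C(C)(C)C)[Al-](OCCOC)(OCCOC)O1 | intermediate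
9 | (3S,4Z)‑6‑[(tert‑butyldiphenylsilyl)oxy]‑5‑iodohexa‑1,4‑dien‑3‑ol | C=C[C@H](O)/C=C(\I)CO[Si](c1ccccc1)(c1ccccc1)C(C)(C)C | intermediate
10 | 2‑[(phenylsulfonyl)methyl]prop‑2‑enoyl chloride | C=C(CS(=O)(=O)c1ccccc1)C(Cl)=O | intermediate
11 | (3S,4Z)‑6‑[(tert‑butyldiphenylsilyl)oxy]‑5‑iodohexa‑1,4‑dien‑3‑yl 2‑[(phenylsulfonyl)methyl]prop‑2‑enoate | C=C[C@H](OC(=O)C(=C)CS(=O)(=O)c1ccccc1)/C=C(\I)CO[Si](c1ccccc1)(c1ccccc1)C(C)(C)C | intermediate
12 | (5S)‑5‑[(1Z)‑3‑[(tert‑butyldiphenylsilyl)oxy]‑2‑iodoprop‑1‑en‑1‑yl]‑3‑[(phenylsulfonyl)methyl]furan‑2(5H)‑one | O=C1O[C@H](/C=C(\I)CO[Si](c2ccccc2)(c2ccccc2)C(C)(C)C)C=C1CS(=O)(=O)c1ccccc1 | intermediate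
13 | but‑3‑en‑1‑ylzinc bromide | C=CCC[Zn]Br | starting material
14 | (5R)‑5‑[(1E)‑2‑{[(tert‑butyldiphenylsilyl)oxy]methyl}hexa‑1,5‑dien‑1‑yl]‑3‑[(phenylsulfonyl)methyl]furan‑2(5H)‑one | O=C1O[C@H](/C=C(/CO[Si](c2ccccc2)(c2ccccc2)C(C)(C)C)CCC=C)C=C1CS(=O)(=O)c1ccccc1 | intermediate
15 | (R)‑2,2‑dimethyl‑1,3‑dioxolane‑4‑carbaldehyde (commercial acetonide of D‑glyceraldehyde) | O=C[C@H]1COC(C)(C)O1 | starting material
16 | (4S)‑4‑ethynyl‑2,2‑dimethyl‑1,3‑dioxolane | C#C[C@H]1COC(C)(C)O1 | intermediate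
17 | methyl 2‑[(4S)‑2,2‑dimethyl‑1,3‑dioxolan‑4‑yl]prop‑2‑enoate | C=C(C(=O)OC)[C@H]1COC(C)(C)O1 | intermediate
18 | methyl (2E,6E)‑6‑{[(tert‑butyldiphenylsilyl)oxy]methyl}‑2‑[(4S)‑2,2‑dimethyl‑1,3‑dioxolan‑4‑yl]‑7‑{(2R)‑5‑oxo‑4‑[(phenylsulfonyl)methyl]‑2,5‑dihydrofuran‑2‑yl}hepta‑2,6‑dienoate | O=C1O[C@H](/C=C(/CO[Si](c2ccccc2)(c2ccccc2)C(C)(C)C)CC/C=C(/C(=O)OC)[C@H]2COC(C)(C)O2)C=C1CS(=O)(=O)c1ccccc1 | intermediate
19 | methyl (1(10)E,4E,6R,7S,8S,9S)‑15‑[(tert‑butyldiphenylsilyl)oxy]‑8,9‑(isopropylidenedioxy)germacra‑1(10),4,11(13)‑trien‑12,6‑olid‑14‑oate | C=C1C(=O)O[C@@H]2/C=C(/CO[Si](c3ccccc3)(c3ccccc3)C(C)(C)C)CC/C=C(/C(=O)OC)[C@@H]3OC(C)(C)O[C@H]3[C@@H]12 | intermediate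
20 | methyl (1(10)E,4E)‑15‑[(tert‑butyldiphenylsilyl)oxy]‑8,9‑dihydroxygermacra‑1(10),4,11(13)‑trien‑12,6‑olid‑14‑oate (CIP 6R,7R,8S,9S) | C=C1C(=O)O[C@@H]2/C=C(/CO[Si](c3ccccc3)(c3ccccc3)C(C)(C)C)CC/C=C(/C(=O)OC)[C@H](O)[C@@H](O)[C@@H]12 | intermediate
21 | angelic acid, (2Z)‑2‑methylbut‑2‑enoic acid | C/C=C(/C)C(=O)O | starting material
22 | (2Z)‑2‑methylbut‑2‑enoic 2,4,6‑trichlorobenzoic anhydride | C/C=C(/C)C(=O)OC(=O)c1c(Cl)cc(Cl)cc1Cl | intermediate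
23 | methyl (1(10)E,4E,6R,7S,8S,9S)‑8‑(angeloyloxy)‑15‑[(tert‑butyldiphenylsilyl)oxy]‑9‑hydroxygermacra‑1(10),4,11(13)‑trien‑12,6‑olid‑14‑oate | C=C1C(=O)O[C@@H]2/C=C(/CO[Si](c3ccccc3)(c3ccccc3)C(C)(C)C)CC/C=C(/C(=O)OC)[C@H](O)[C@@H](OC(=O)/C(C)=C\C)[C@@H]12 | intermediate
24 | methyl (1(10)E,4E,6R,7S,8S,9S)‑9‑acetoxy‑8‑(angeloyloxy)‑15‑[(tert‑butyldiphenylsilyl)oxy]germacra‑1(10),4,11(13)‑trien‑12,6‑olid‑14‑oate | C=C1C(=O)O[C@@H]2/C=C(/CO[Si](c3ccccc3)(c3ccccc3)C(C)(C)C)CC/C=C(/C(=O)OC)[C@H](OC(C)=O)[C@@H](OC(=O)/C(C)=C\C)[C@@H]12 | intermediate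
25 | CNP0216801.4, methyl (1(10)E,4E,6R,7S,8S,9S)‑9‑acetoxy‑8‑(angeloyloxy)‑15‑hydroxygermacra‑1(10),4,11(13)‑trien‑12,6‑olid‑14‑oate | C=C1C(=O)O[C@@H]2/C=C(/CO)CC/C=C(/C(=O)OC)[C@H](OC(C)=O)[C@@H](OC(=O)/C(C)=C\C)[C@@H]12 | target

**Step count**
Total: 15 steps. Longest linear sequence: 12 steps (steps 2–7, then 10–15, counted from 3). Steps 1 and 8–9 are side branches.

**Three steps most likely to fail**

Step 11 (radical ring closure). The risks are hydrogen abstraction at other sites (the tertiary allylic C9–H, the C3 allylic CH2) and the rate of a ten‑membered closure. The fallback makes the radical at a site that is unambiguous and fixes the C9 acetate before ring closure. It sets out from 18. Acid hydrolysis of the acetonide gives the seco‑diol F1. Trimethyl orthoacetate/PPTS followed by aqueous acetic acid opens the cyclic orthoester to the secondary acetate with a free primary C8 hydroxyl, F2. F2 is cyclised by hydrogen‑bond‑assisted α‑hydroxy C–H abstraction (Ir[dF(CF3)ppy]2(dtbbpy)PF6, quinuclidine, Bu4N H2PO4, MeCN, blue LEDs, 2 mM); the α‑hydroxyalkyl radical closes onto C7 with the same SH2′ loss of PhSO2• to give the 8‑hydroxy 9‑acetate macrocycle F3. Angeloylation of F3 under the conditions of step 13 comes back to the route at 24.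

Step 10 (cross‑metathesis). The acrylate 17 is 1,1‑disubstituted with a branched α‑substituent and may react slowly or give E/Z mixtures with the valuable diene 14. The fallback moves the metathesis to the small fragment and makes the fragment union a cross‑coupling. It sets out from 17 and 12. Cross‑metathesis of 17 with 4‑bromobut‑1‑ene in large excess (second‑generation Hoveyda–Grubbs catalyst) gives methyl (2E)‑5‑bromo‑2‑[(4S)‑2,2‑dimethyl‑1,3‑dioxolan‑4‑yl]pent‑2‑enoate F4. Zinc insertion (Zn, LiCl, THF) gives the alkylzinc bromide F5, and Pd(dppf)Cl2‑catalysed Negishi coupling of F5 with vinyl iodide 12 comes back to the route at 18, bypassing 14.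

Step 13 (regioselective angeloylation of the 8,9‑diol). The O8/O9 preference is an argument, not a precedent, and acyl or lactone migration is possible. The fallback replaces direct selective acylation by temporary protection. It sets out from 20. Silylation at −78 °C (TESCl, imidazole) gives the 8‑O‑triethylsilyl ether F6 and acetylation of O9 gives the 8‑O‑triethylsilyl 9‑acetate F7. Brief HF·pyridine at 0 °C removes only the triethylsilyl group and gives the 8‑hydroxy 9‑acetate F3 already described, and Yamaguchi angeloylation comes back to the route at 24.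

**Further compounds**
F1 | step 11 | methyl (2E,6E)‑6‑{[(tert‑butyldiphenylsilyl)oxy]methyl}‑2‑[(1S)‑1,2‑dihydroxyethyl]‑7‑{(2R)‑5‑oxo‑4‑[(phenylsulfonyl)methyl]‑2,5‑dihydrofuran‑2‑yl}hepta‑2,6‑dienoate | O=C1O[C@H](/C=C(/CO[Si](c2ccccc2)(c2ccccc2)C(C)(C)C)CC/C=C(/C(=O)OC)[C@H](O)CO)C=C1CS(=O)(=O)c1ccccc1
F2 | step 11 | methyl (2E,6E)‑2‑[(1S)‑1‑acetoxy‑2‑hydroxyethyl]‑6‑{[(tert‑butyldiphenylsilyl)oxy]methyl}‑7‑{(2R)‑5‑oxo‑4‑[(phenylsulfonyl)methyl]‑2,5‑dihydrofuran‑2‑yl}hepta‑2,6‑dienoate | O=C1O[C@H](/C=C(/CO[Si](c2ccccc2)(c2ccccc2)C(C)(C)C)CC/C=C(/C(=O)OC)[C@H](OC(C)=O)CO)C=C1CS(=O)(=O)c1ccccc1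
F3 | step 11 | methyl (1(10)E,4E)‑9‑acetoxy‑15‑[(tert‑butyldiphenylsilyl)oxy]‑8‑hydroxygermacra‑1(10),4,11(13)‑trien‑12,6‑olid‑14‑oate, configured at C6–C9 as in 25 | C=C1C(=O)O[C@@H]2/C=C(/CO[Si](c3ccccc3)(c3ccccc3)C(C)(C)C)CC/C=C(/C(=O)OC)[C@H](OC(C)=O)[C@@H](O)[C@@H]12
F4 | step 10 | methyl (2E)‑5‑bromo‑2‑[(4S)‑2,2‑dimethyl‑1,3‑dioxolan‑4‑yl]pent‑2‑enoate | BrCC/C=C(/C(=O)OC)[C@H]1COC(C)(C)O1
F5 | step 10 | [(3E)‑4‑[(4S)‑2,2‑dimethyl‑1,3‑dioxolan‑4‑yl]‑5‑methoxy‑5‑oxopent‑3‑en‑1‑yl]zinc bromide | Br[Zn]CC/C=C(/C(=O)OC)[C@H]1COC(C)(C)O1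
F6 | step 13 | methyl (1(10)E,4E)‑15‑[(tert‑butyldiphenylsilyl)oxy]‑9‑hydroxy‑8‑[(triethylsilyl)oxy]germacra‑1(10),4,11(13)‑trien‑12,6‑olid‑14‑oate, configured as in 25 | C=C1C(=O)O[C@@H]2/C=C(/CO[Si](c3ccccc3)(c3ccccc3)C(C)(C)C)CC/C=C(/C(=O)OC)[C@H](O)[C@@H](O[Si](CC)(CC)CC)[C@@H]12
F7 | step 13 | methyl (1(10)E,4E)‑9‑acetoxy‑15‑[(tert‑butyldiphenylsilyl)oxy]‑8‑[(triethylsilyl)oxy]germacra‑1(10),4,11(13)‑trien‑12,6‑olid‑14‑oate, configured as in 25 | C=C1C(=O)O[C@@H]2/C=C(/CO[Si](c3ccccc3)(c3ccccc3)C(C)(C)C)CC/C=C(/C(=O)OC)[C@H](OC(C)=O)[C@@H](O[Si](CC)(CC)CC)[C@@H]12
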